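**Remark on the chemistry (assumption).** The target is numbered as a 1-aryl-1,2-dihydronaphthalene lignan: C1 carries ring C, C2 the acetoxymethyl group (its carbon is C9), C3 the formyl group, C4 is the vinylic CH, and ring A runs C4a–C5–C6(OMe)–C7(OH)–C8–C8a. Read this way the SMILES corresponds to (1S,2R), the 1,2-trans isomer.

## Analysis of the target

The target is a cyclolignan built on a 1-aryl-1,2-dihydronaphthalene. Ring A is a guaiacol (methoxy on C6, hydroxyl on C7), ring B holds the two sp3 carbons C1 and C2 and the C3=C4 bond of an enal, and ring C (4-hydroxy-3-methoxyphenyl) sits on C1. The only stereocenters are C1 (S) and C2 (R); they are adjacent and trans, C1 being doubly benzylic and C2 carrying the acetoxymethyl arm. The sensitive groups are the enal, the base-labile primary acetate, two oxidizable phenols, and a dihydronaphthalene that aromatizes with quinone-type oxidants. Because an aliphatic alcohol cannot be acetylated cleanly beside two free phenols, the acetate has to be in place before either phenol is set free. The synthesis is hard because the two vanillyl-derived halves sit at different oxidation levels (C9 as an alcohol ester, the C3 substituent as an aldehyde), and the trans dyad has to be set without a ring to help. The strategy rests on ring A: its hydroxyl-bearing C7 and methoxy-bearing C6 are adjacent, and its fusion carbons C4a and C8a carry C4 and C1. This is the pattern left when a 4-methoxyfuran-2-yl group adds a tethered alkyne across its 2,5-positions and the oxygen bridge opens toward C7.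

## Retrosynthetic reasoning

The last operation is removal of the ring C protecting group, so 18 is traced to its methoxymethyl ether 17. An acetal-type ether is used because it must outlast a Grignard reagent, an ylide and a fluoride-mediated desilylation earlier in the route; an aryl silyl ether would not survive the last of these.

Ring A of 17 is taken apart next. Re-forming the oxygen bridge between C4a and C7 leads to the oxanorbornadiene 16, and cutting C4a–C8a and C7–C8 in a retro-[4+2] sense gives the acyclic furan–alkyne 15. This cut removes two rings and two skeletal bonds at once. It leaves a precursor in which both stereocenters, the acetate and the enal are already present, and the cycloaddition creates no lasting stereocenter. The forward reaction has to bring an unactivated terminal alkyne onto the furan and open the bridge at C4a rather than at C7.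

The C3=C4 bond of 15 is cut as an aldol condensation between aldehyde 10 and 4-methoxyfuran-2-carbaldehyde 14. The disconnection is convergent. The enolizable position of 10 is C3, so C2 cannot epimerize. The condensation should give the E-enal, which places the furan cis to C2 as the cycloaddition requires.

Aldehyde 14 is traced through its acetals 13 and 12 to 4-bromofuran-2-carbaldehyde 11. The C–O bond at the furan 4-position is made by copper-catalysed exchange of bromide, with the aldehyde masked.

The formyl carbon of 10 is removed in the retrosynthetic sense (enol ether 9, a one-carbon homologation forward), and the acetate is traced through alcohol 8 to the silyl ether 7 and then to aldehyde 6. This detour has a stereochemical reason. The C1–C2 bond is to be made by attack of an enamine on a metal-bound propargylic cation. That reaction is expected to place the aryl group and the α-substituent of the aldehyde syn when the chain is drawn carbonyl–C2–C1–alkyne. The target needs the acetoxymethyl arm and the aryl group syn when the chain is drawn C3–C2–C1–alkyne. The carbonyl carbon of the aldehyde partner must therefore become C3, and its α-substituent must become C9. The opposite assignment would need the anti isomer.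

Aldehyde 6 is cut at C1–C2 into the racemic propargylic alcohol 4 and the silyloxy aldehyde 5. The forward step must set C2 by catalyst control and C1 relative to it; the carbinol centre of 4 is erased on ionization.

Alcohol 4 comes from aldehyde 2 and ethynylmagnesium bromide 3, and 2 from vanillin 1.

## Alternatives that were turned down

Alternative 1: The bonds from C1 to ring C and from C2 to C9 are cut together. The key step would give A1, a 1,1-diaryl-2-boryl-3-silylpropane, from the Z-styrenyl boronate A2 (ring A with its C4 aldehyde masked), the silylmethyl Grignard reagent A3 and the ring C aryl triflate A4. The boron ate complex from A2 and A3 would react with a palladium catalyst carrying a chiral ferrocenyl bisphosphine; the aryl group adds to C1 while the silylmethyl group migrates from boron to C2.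
- For: both stereocenters come from one catalyst-controlled, stereospecific anti addition across an alkene of defined geometry, and both arenes are bought rather than built.
- Against: a β-aryl alkenyl boronate with an ortho substituent is a hindered substrate for the metallate shift, and direct coupling of A2 with A4 competes. After A1 the C–B bond must become the C2–C3 bond with a two-carbon aldehyde arm, the C–Si bond must be oxidized and the alcohol acetylated, ring B must be closed by an intramolecular aldol condensation, and the protecting groups removed. That is at least six further operations, some of them oxidations next to electron-rich arenes.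
- Comparison: on stereocontrol this alternative is stronger than the chosen route, whose propargylation promises only moderate diastereocontrol. The chosen route offers a one-step endgame, correct oxidation levels at C9 and at the formyl carbon from the start, and a ring A pattern fixed by the furan.

Alternative 2: The C2–C3 bond is cut. The acyclic diester A6 (a propanoate arm on C1 and a β-keto ester arm on ring A) would be converted into its dianion with a lithium amide and oxidized with a copper carboxylate, closing ring B as the 4-oxotetralin diester A5.
- For: a six-membered ring closure by intramolecular enolate coupling is well disposed, both new centres are α to carbonyl groups and can settle into the trans,trans arrangement relative to C1, and C1 can be set beforehand by a robust asymmetric conjugate arylation.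
- Against: every functional group of A5 is at the wrong oxidation level. The C4 ketone must be reduced and eliminated, and the two esters must be differentiated into an acetoxymethyl group and an aldehyde, about six steps in all. The strong base and stoichiometric oxidant also meet two electron-rich arenes.
- Comparison: the ring closure of this alternative is on firmer ground than the cycloaddition chosen here. The chosen route gives redox economy in return: the acetate and the enal are carried through the key step and one deprotection remains.

Alternative 3: The bonds C1–C2 and C3–C4 are cut across ring B. Irradiation of the 2-benzylbenzaldehyde A8 at 365 nm would give a hydroxy-o-quinodimethane, which adds the acetoxy enal A9 in the presence of a titanium alkoxide and a TADDOL-type diol to give the 4-hydroxytetralin-3-carbaldehyde A7. Dehydration and desilylation would finish the synthesis.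
- For: this is the most convergent and shortest plan, with every substituent delivered in the right place and the relative configuration following from an endo transition state.
- Against: enantiocontrol depends on a titanium-bound dienol meeting a weakly coordinating, monodentate enal. A9 can lose acetate or isomerize at its double bond under irradiation, and the aryl-substituted photoenol must adopt one geometry for C1 and C2 to come out trans.
- Comparison: on step economy this alternative is stronger. The chosen route instead sets both stereocenters by ground-state catalysis before any ring is formed, and its key step cannot erode them because it creates no stereocenter.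

Key step: step 10

## Route

Step 1
Reactants: 1 vanillin (4-hydroxy-3-methoxybenzaldehyde)
Product: 2 3-methoxy-4-(methoxymethoxy)benzaldehyde
Conditions: MOMCl, iPr2NEt, CH2Cl2, 0 °C to rt
Reagents that add atoms: chloromethyl methyl ether, COCCl
Why: O-Alkylation of the phenol (Williamson-type) gives an aryl MOM ether that withstands the Grignard reagent, the ylide and the fluoride used later, which an aryl silyl ether would not survive in step 5.

Step 2
Reactants: 2 3-methoxy-4-(methoxymethoxy)benzaldehyde; 3 ethynylmagnesium bromide
Product: 4 1-[3-methoxy-4-(methoxymethoxy)phenyl]prop-2-yn-1-ol (racemic)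
Conditions: THF, 0 °C; aq. NH4Cl
Reagents that add atoms: none
Why: 1,2-Addition of the alkynyl Grignard reagent gives the terminal propargylic alcohol needed for allenylidene formation; the racemate is used because step 3 erases this centre.

Step 3
Reactants: 4 1-[3-methoxy-4-(methoxymethoxy)phenyl]prop-2-yn-1-ol; 5 3-[(tert-butyldimethylsilyl)oxy]propanal
Product: 6 (2S,3R)-2-{[(tert-butyldimethylsilyl)oxy]methyl}-3-[3-methoxy-4-(methoxymethoxy)phenyl]pent-4-ynal
Conditions: [Cp*RuCl(μ-SMe)]2 (5 mol%), NH4BF4 (10 mol%), (S)-2-{bis[3,5-bis(trifluoromethyl)phenyl](trimethylsilyloxy)methyl}pyrrolidine (10 mol%), 5 (3 equiv), toluene, rt; short silica filtration, used at once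
Reagents that add atoms: none
Why: Cooperative ruthenium/enamine propargylic substitution: 4 ionizes to a ruthenium allenylidene whose γ-carbon is attacked by the E-enamine of 5. The (S)-amine shields one enamine face and should set C2 as (S), and an open transition state in which ring C turns away from the aminovinyl unit should place aryl and silyloxymethyl syn, that is (2S,3R). Only moderate control is expected at C1, so the C1 epimer is carried along and removed by chromatography at 10.

Step 4
Reactants: 6 (2S,3R)-2-{[(tert-butyldimethylsilyl)oxy]methyl}-3-[3-methoxy-4-(methoxymethoxy)phenyl]pent-4-ynal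
Product: 7 tert-butyl({(2R,3R)-2-(2-methoxyethenyl)-3-[3-methoxy-4-(methoxymethoxy)phenyl]pent-4-yn-1-yl}oxy)dimethylsilane (E/Z mixture at the enol ether)
Conditions: MeOCH2PPh3Cl, KN(SiMe3)2, THF, −78 °C to 0 °C
Reagents that add atoms: (methoxymethyl)triphenylphosphonium chloride, COC[P+](c1ccccc1)(c1ccccc1)c1ccccc1.[Cl-]
Why: Wittig methoxymethylenation adds the carbon that becomes the formyl carbon. α-Branched β-silyloxy aldehydes of this kind take a preformed ylide at low temperature without epimerization, and the enol ether geometry is of no consequence.

Step 5
Reactants: 7 tert-butyl({(2R,3R)-2-(2-methoxyethenyl)-3-[3-methoxy-4-(methoxymethoxy)phenyl]pent-4-yn-1-yl}oxy)dimethylsilane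
Product: 9 (2R,3R)-2-(2-methoxyethenyl)-3-[3-methoxy-4-(methoxymethoxy)phenyl]pent-4-yn-1-yl acetate (E/Z mixture), via free primary alcohol 8 (not isolated)
Conditions: Bu4NF, AcOH, THF, 0 °C to rt; then Et3N, Ac2O, DMAP (cat.), rt
Reagents that add atoms: acetic anhydride, CC(=O)OC(C)=O
Why: Buffered fluoride cleaves the primary silyl ether and leaves the MOM ether, enol ether and alkyne alone, with the buffer keeping the medium from deprotonating the benzylic-propargylic C1–H. Acetylation in the same flask (nucleophilic acyl substitution) fixes the C9 acetate while no phenol is free.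

Step 6
Reactants: 9 (2R,3R)-2-(2-methoxyethenyl)-3-[3-methoxy-4-(methoxymethoxy)phenyl]pent-4-yn-1-yl acetate
Product: 10 (2S,3R)-3-[3-methoxy-4-(methoxymethoxy)phenyl]-2-(2-oxoethyl)pent-4-yn-1-yl acetate
Conditions: 1 M HCl, THF, 0 °C to rt; chromatographic removal of the C1 epimer
Reagents that add atoms: water, O
Why: Acid-catalysed enol ether hydrolysis (protonation at the β-carbon, collapse of the hemiacetal) unveils the aldehyde. The acetate and the aryl MOM ether tolerate cold dilute acid, and C2 is not α to the new carbonyl group.

Step 7
Reactants: 11 4-bromofuran-2-carbaldehyde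
Product: 12 4-bromo-2-(dimethoxymethyl)furan
Conditions: HC(OMe)3, p-TsOH (cat.), MeOH, rt
Reagents that add atoms: trimethyl orthoformate, COC(OC)OC; methanol, CO
Why: Acid-catalysed acetalization masks the non-enolizable aldehyde against hydride-transfer and addition pathways under the hot methoxide of step 8.

Step 8
Reactants: 12 4-bromo-2-(dimethoxymethyl)furan
Product: 14 4-methoxyfuran-2-carbaldehyde, via methoxy acetal 13 (not isolated)
Conditions: NaOMe (3 equiv), CuBr (10 mol%), MeOH/DMF, 100 °C; then 1 M HCl, THF, 0 °C
Reagents that add atoms: sodium methoxide, C[O-].[Na+]; water, O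
Why: Ullmann-type copper-catalysed substitution of the furan β-bromide by methoxide. The cold acidic work-up hydrolyses the acetal, which is much more labile than the enol-ether-like methoxyfuran.

Step 9
Reactants: 10 (2S,3R)-3-[3-methoxy-4-(methoxymethoxy)phenyl]-2-(2-oxoethyl)pent-4-yn-1-yl acetate; 14 4-methoxyfuran-2-carbaldehyde
Product: 15 (2R,3R)-2-[(1E)-1-(4-methoxyfuran-2-yl)-3-oxoprop-1-en-2-yl]-3-[3-methoxy-4-(methoxymethoxy)phenyl]pent-4-yn-1-yl acetate
Conditions: pyrrolidine (20 mol%), PhCO2H (20 mol%), 14 (1.5 equiv), CH2Cl2, rt to 40 °C
Reagents that add atoms: none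
Why: Amine-catalysed cross-aldol condensation: the enamine of 10 adds to the iminium ion of non-enolizable 14 and the amine is eliminated. Only C3 is enolizable, so C1 and C2 are untouched, and the trisubstituted enal should form as the favoured E isomer with the furan trans to the formyl group and cis to C2.

Step 10
Reactants: 15 (2R,3R)-2-[(1E)-1-(4-methoxyfuran-2-yl)-3-oxoprop-1-en-2-yl]-3-[3-methoxy-4-(methoxymethoxy)phenyl]pent-4-yn-1-yl acetate
Product: 17 [(1S,2R)-3-formyl-7-hydroxy-6-methoxy-1-[3-methoxy-4-(methoxymethoxy)phenyl]-1,2-dihydronaphthalen-2-yl]methyl acetate, via oxanorbornadiene cycloadduct 16 (not isolated)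
Conditions: toluene (0.01 M), BHT (10 mol%), 150 °C, sealed tube, Ar; then CSA (20 mol%), rt
Reagents that add atoms: none
Why: Proposed new method: on heating, the 4-methoxyfuran, whose C5 is its most electron-rich carbon, should add across its 2,5-positions to the tethered terminal alkyne in a concerted suprafacial [4+2]; the C4a–C8a bond closes ring B as the fused six-membered ring of a type 1 intramolecular Diels–Alder reaction over the four-atom tether C4=C3–C2–C1, whose E-enal geometry holds furan and C2 cis, and the C7–C8 bond completes the carbocycle that becomes ring A, giving 16. Acid then protonates the bridge oxygen and breaks C4a–O, because that cation is tertiary, allylic to C8=C8a and stabilized through C5=C6 by the C6 methoxy group as an oxocarbenium ion, whereas cleavage of C7–O would give a cation the methoxy group cannot reach; loss of H7 aromatizes ring A with the hydroxyl on C7. The closest known reaction type is the intramolecular Diels–Alder reaction of furans with tethered alkynes followed by opening of the oxanorbornadiene to a phenol, established for activated alkynes, heteroatom tethers and amino-substituted furans but not for an unactivated alkyne on an all-carbon tether. No lasting stereocenter is formed: the two bridgehead centres of 16 vanish on aromatization, so attack on either furan face leads to 17, and C1 and C2, neither of them enolizable, are carried through unchanged. The step needs the right phenol regiochemistry, which the fixed 2,4-substitution of the furan and the methoxy-directed bridge opening secure. It also needs chemoselectivity against intermolecular cycloaddition of furan and enal units and against a [3,3] shift of the 1,5-enyne, which high dilution and the lowest workable temperature address. Aromatization is irreversible and should pull the reversible furan cycloaddition forward; gold or platinum activation of the alkyne is avoided because it proceeds through arene oxides and can give isomeric phenols.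

Step 11
Reactants: 17 [(1S,2R)-3-formyl-7-hydroxy-6-methoxy-1-[3-methoxy-4-(methoxymethoxy)phenyl]-1,2-dihydronaphthalen-2-yl]methyl acetate
Product: 18 [(1S,2R)-3-formyl-7-hydroxy-1-(4-hydroxy-3-methoxyphenyl)-6-methoxy-1,2-dihydronaphthalen-2-yl]methyl acetate
Conditions: TFA/CH2Cl2 (1:5), 0 °C
Reagents that add atoms: none
Why: Acidolysis of the aryl MOM acetal through its oxocarbenium ion frees the ring C phenol. The primary acetate, the enal and both stereocenters are stable to cold trifluoroacetic acid.

## Compound list

1 | vanillin (4-hydroxy-3-methoxybenzaldehyde) | COc1cc(C=O)ccc1O | starting material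
2 | 3-methoxy-4-(methoxymethoxy)benzaldehyde | COCOc1ccc(C=O)cc1OC | intermediate
3 | ethynylmagnesium bromide | C#C[Mg]Br | starting material
4 | 1-[3-methoxy-4-(methoxymethoxy)phenyl]prop-2-yn-1-ol (racemic) | C#CC(O)c1ccc(OCOC)c(OC)c1 | intermediate
5 | 3-[(tert-butyldimethylsilyl)oxy]propanal | O=CCCO[Si](C)(C)C(C)(C)C | starting material
6 | (2S,3R)-2-{[(tert-butyldimethylsilyl)oxy]methyl}-3-[3-methoxy-4-(methoxymethoxy)phenyl]pent-4-ynal | C#C[C@H](c1ccc(OCOC)c(OC)c1)[C@@H](CO[Si](C)(C)C(C)(C)C)C=O | intermediate
7 | tert-butyl({(2R,3R)-2-(2-methoxyethenyl)-3-[3-methoxy-4-(methoxymethoxy)phenyl]pent-4-yn-1-yl}oxy)dimethylsilane (E/Z mixture) | C#C[C@H](c1ccc(OCOC)c(OC)c1)[C@@H](CO[Si](C)(C)C(C)(C)C)C=COC | intermediate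
8 | (2R,3R)-2-(2-methoxyethenyl)-3-[3-methoxy-4-(methoxymethoxy)phenyl]pent-4-yn-1-ol (E/Z mixture) | C#C[C@H](c1ccc(OCOC)c(OC)c1)[C@@H](CO)C=COC | intermediate
9 | (2R,3R)-2-(2-methoxyethenyl)-3-[3-methoxy-4-(methoxymethoxy)phenyl]pent-4-yn-1-yl acetate (E/Z mixture) | C#C[C@H](c1ccc(OCOC)c(OC)c1)[C@@H](COC(C)=O)C=COC | intermediate
10 | (2S,3R)-3-[3-methoxy-4-(methoxymethoxy)phenyl]-2-(2-oxoethyl)pent-4-yn-1-yl acetate | C#C[C@H](c1ccc(OCOC)c(OC)c1)[C@@H](COC(C)=O)CC=O | intermediate
11 | 4-bromofuran-2-carbaldehyde | O=Cc1cc(Br)co1 | starting material
12 | 4-bromo-2-(dimethoxymethyl)furan | COC(OC)c1cc(Br)co1 | intermediate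
13 | 2-(dimethoxymethyl)-4-methoxyfuran | COC(OC)c1cc(OC)co1 | intermediate
14 | 4-methoxyfuran-2-carbaldehyde | O=Cc1cc(OC)co1 | intermediate
15 | (2R,3R)-2-[(1E)-1-(4-methoxyfuran-2-yl)-3-oxoprop-1-en-2-yl]-3-[3-methoxy-4-(methoxymethoxy)phenyl]pent-4-yn-1-yl acetate | C#C[C@H](c1ccc(OCOC)c(OC)c1)[C@@H](COC(C)=O)/C(C=O)=C\c1cc(OC)co1 | intermediate
16 | [(1S,2R)-3-formyl-6-methoxy-1-[3-methoxy-4-(methoxymethoxy)phenyl]-1,2,4a,7-tetrahydro-4a,7-epoxynaphthalen-2-yl]methyl acetate (oxygen bridge C4a–C7; either bridgehead epimer, not assigned) | O=CC1=CC23OC(C=C2[C@H](c4ccc(OCOC)c(OC)c4)[C@H]1COC(C)=O)C(OC)=C3 | intermediate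
17 | [(1S,2R)-3-formyl-7-hydroxy-6-methoxy-1-[3-methoxy-4-(methoxymethoxy)phenyl]-1,2-dihydronaphthalen-2-yl]methyl acetate | COc1cc([C@H]2c3cc(O)c(OC)cc3C=C(C=O)[C@@H]2COC(C)=O)ccc1OCOC | intermediate
18 | [(1S,2R)-3-formyl-7-hydroxy-1-(4-hydroxy-3-methoxyphenyl)-6-methoxy-1,2-dihydronaphthalen-2-yl]methyl acetate | COc1cc([C@H]2c3cc(O)c(OC)cc3C=C(C=O)[C@@H]2COC(C)=O)ccc1O | target

## Step count and least certain steps

Total: 11 steps. Longest linear sequence: 9 steps (steps 1–6, 9, 10 and 11 from vanillin); steps 7 and 8 form the furan branch.

**Step 10 (key step, proposed new method).** The most likely failure is insufficient reactivity: the alkyne is unactivated and the donor character of the methoxyfuran is lowered by conjugation with the enal. The cycloaddition may then lose out to retro-cycloaddition, to intermolecular [4+2] reactions between furan and enal units, to a [3,3] shift of the 1,5-enyne at higher temperature, or to thermal degradation of the methoxyfuran.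

The fallback uses known chemistry only; it sets out from 2 and returns at 18.
- (S)-4-Benzyl-3-(pent-4-enoyl)-1,3-oxazolidin-2-one F1 would be made from (S)-4-benzyl-1,3-oxazolidin-2-one, n-BuLi and pent-4-enoyl chloride.
- Its Z boron enolate (Bu2BOTf, iPr2NEt) would be added to 2 in an Evans syn aldol reaction to give the adduct F2, which fixes C2.
- LiBH4 would release the diol F3, and Ac2O in pyridine would give the diacetate F4.
- Lemieux–Johnson cleavage of the allyl group (OsO4 cat., NaIO4, 2,6-lutidine) would give the aldehyde F5.
- The amine-catalysed condensation of step 9, now with a second equivalent of 2 serving as ring A, would give the E-enal F6.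
- Trifluoroacetic acid would ionize the benzylic acetate to a cation stabilized by ring C. Ring A attacks it para to its methoxy group in an intramolecular Friedel–Crafts alkylation, trans to the C2 substituent, closing ring B to the bis-MOM ether F7. Continued exposure cleaves both MOM ethers to 18.

**Step 3.** Control at the propargylic carbon may be poor, or the open transition state may favour the anti arrangement, so that the needed syn isomer becomes the minor one. β-Elimination of the silyloxy group from the enamine is a lesser risk.

The fallback exchanges the roles of the two arms on C2; it sets out from 4 and returns at 10.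
- Alcohol 4 would be coupled under the same ruthenium/amine conditions with 4,4-dimethoxybutanal and the (R)-configured amine, giving aldehyde F8. Here the carbonyl carbon becomes C9, so the anti isomer is the one needed.
- F8 would be reduced in the same flask with NaBH4 to the alcohol F9, at which stage the diastereomers are separated.
- Acetylation would give F10, and mild aqueous acid would hydrolyse its dimethyl acetal to 10.
- Whichever relative configuration the propargylation favours, one of the two aldehyde partners places the major isomer in the needed series.

**Step 9.** The β-branched aldehyde may condense slowly with the electron-rich furfural, leaving room for self-condensation of 10, aminolysis of the acetate, or incomplete E selectivity.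

The fallback replaces the amine-catalysed condensation by a Lewis-acid acetal–enol ether addition; it sets out from 9 and returns at 15.
- Enol ether 9 would be added to acetal 13 (isolated for this purpose before the acidic work-up of step 8) with catalytic BF3·OEt2 in CH2Cl2 at −40 °C, a Müller–Cunradi–Pieroh-type reaction, giving the β-methoxy acetal F11.
- Warming F11 in aqueous acetic acid with NaOAc would eliminate methanol and hydrolyse the acetal to the E-enal 15.

**Step 8.** Hot methoxide may cause protodebromination or ring degradation of the electron-rich furan before the copper-catalysed exchange is complete.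

The fallback makes the C–O bond from boron instead; it sets out from 12 and returns at 13.
- Bromine–lithium exchange on 12 (n-BuLi, THF, −78 °C) and trapping with 2-isopropoxy-4,4,5,5-tetramethyl-1,3,2-dioxaborolane would give the boronate F12.
- Chan–Lam oxidative coupling of F12 with methanol (Cu(OAc)2, DMAP, air, rt) would give 13, which is hydrolysed to 14 as in step 8.

## Further compounds

F1 | step 10 | (S)-4-benzyl-3-(pent-4-enoyl)-1,3-oxazolidin-2-one | C=CCCC(=O)N1[C@@H](Cc2ccccc2)COC1=O
F2 | step 10 | (4S)-4-benzyl-3-{(2S,3S)-3-hydroxy-3-[3-methoxy-4-(methoxymethoxy)phenyl]-2-(prop-2-en-1-yl)propanoyl}-1,3-oxazolidin-2-one | O[C@H](c1ccc(OCOC)c(OC)c1)[C@@H](C(=O)N1[C@@H](Cc2ccccc2)COC1=O)CC=C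
F3 | step 10 | (1S,2R)-1-[3-methoxy-4-(methoxymethoxy)phenyl]-2-(prop-2-en-1-yl)propane-1,3-diol | O[C@H](c1ccc(OCOC)c(OC)c1)[C@@H](CO)CC=C
F4 | step 10 | (1S,2R)-2-[(acetyloxy)methyl]-1-[3-methoxy-4-(methoxymethoxy)phenyl]pent-4-en-1-yl acetate | CC(=O)O[C@H](c1ccc(OCOC)c(OC)c1)[C@@H](COC(C)=O)CC=C
F5 | step 10 | (1S,2R)-2-[(acetyloxy)methyl]-1-[3-methoxy-4-(methoxymethoxy)phenyl]-4-oxobutyl acetate | CC(=O)O[C@H](c1ccc(OCOC)c(OC)c1)[C@@H](COC(C)=O)CC=O
F6 | step 10 | (1S,2R,3E)-2-[(acetyloxy)methyl]-3-formyl-1,4-bis[3-methoxy-4-(methoxymethoxy)phenyl]but-3-en-1-yl acetate | CC(=O)O[C@H](c1ccc(OCOC)c(OC)c1)[C@@H](COC(C)=O)/C(C=O)=C\c1ccc(OCOC)c(OC)c1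
F7 | step 10 | [(1S,2R)-3-formyl-6-methoxy-7-(methoxymethoxy)-1-[3-methoxy-4-(methoxymethoxy)phenyl]-1,2-dihydronaphthalen-2-yl]methyl acetate | COc1cc([C@H]2c3cc(OCOC)c(OC)cc3C=C(C=O)[C@@H]2COC(C)=O)ccc1OCOC
F8 | step 3 | (2S,3R)-2-(2,2-dimethoxyethyl)-3-[3-methoxy-4-(methoxymethoxy)phenyl]pent-4-ynal | C#C[C@H](c1ccc(OCOC)c(OC)c1)[C@@H](C=O)CC(OC)OC
F9 | step 3 | (2S,3R)-2-(2,2-dimethoxyethyl)-3-[3-methoxy-4-(methoxymethoxy)phenyl]pent-4-yn-1-ol | C#C[C@H](c1ccc(OCOC)c(OC)c1)[C@@H](CO)CC(OC)OC
F10 | step 3 | (2S,3R)-2-(2,2-dimethoxyethyl)-3-[3-methoxy-4-(methoxymethoxy)phenyl]pent-4-yn-1-yl acetate | C#C[C@H](c1ccc(OCOC)c(OC)c1)[C@@H](COC(C)=O)CC(OC)OC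
F11 | step 9 | (2R,3R)-2-[1,1,3-trimethoxy-3-(4-methoxyfuran-2-yl)propan-2-yl]-3-[3-methoxy-4-(methoxymethoxy)phenyl]pent-4-yn-1-yl acetate (mixture of epimers at the two new centres) | C#C[C@H](c1ccc(OCOC)c(OC)c1)[C@@H](COC(C)=O)C(C(OC)OC)C(OC)c1cc(OC)co1
F12 | step 8 | 2-[5-(dimethoxymethyl)furan-3-yl]-4,4,5,5-tetramethyl-1,3,2-dioxaborolane | COC(OC)c1cc(B2OC(C)(C)C(C)(C)O2)co1
A1 | alternative 1 | 1,1-diaryl-2-boryl-3-silylpropane, product of the conjunctive coupling (C1 and C2 set) | COCOc1ccc([C@@H](c2cc(OCOC)c(OC)cc2C2OCCO2)[C@@H](C[Si](C)(C)OC(C)C)B2OC(C)(C)C(C)(C)O2)cc1OC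
A2 | alternative 1 | 2-{(Z)-2-[2-(1,3-dioxolan-2-yl)-4-methoxy-5-(methoxymethoxy)phenyl]ethenyl}-4,4,5,5-tetramethyl-1,3,2-dioxaborolane | COCOc1cc(/C=C\B2OC(C)(C)C(C)(C)O2)c(C2OCCO2)cc1OC
A3 | alternative 1 | [(isopropoxydimethylsilyl)methyl]magnesium chloride | CC(C)O[Si](C)(C)C[Mg]Cl
A4 | alternative 1 | 3-methoxy-4-(methoxymethoxy)phenyl trifluoromethanesulfonate | COCOc1ccc(OS(=O)(=O)C(F)(F)F)cc1OC
A5 | alternative 2 | dimethyl 1-aryl-4-oxotetralin-2,3-dicarboxylate, 1,2-trans and 2,3-trans, product of the oxidative enolate coupling | COCOc1ccc([C@H]2c3cc(OCOC)c(OC)cc3C(=O)[C@@H](C(=O)OC)[C@@H]2C(=O)OC)cc1OC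
A6 | alternative 2 | methyl 3-[4-methoxy-2-(3-methoxy-3-oxopropanoyl)-5-(methoxymethoxy)phenyl]-3-[3-methoxy-4-(methoxymethoxy)phenyl]propanoate, C1 configured as in A5 | COCOc1ccc([C@H](CC(=O)OC)c2cc(OCOC)c(OC)cc2C(=O)CC(=O)OC)cc1OC
A7 | alternative 3 | 4-hydroxytetralin-3-carbaldehyde photoenol adduct (C1-aryl, C3-formyl and C4-hydroxyl cis, C2-acetoxymethyl trans) | COc1cc([C@H]2c3cc(O[Si](C)(C)C(C)(C)C)c(OC)cc3[C@@H](O)[C@@H](C=O)[C@@H]2COC(C)=O)ccc1O[Si](C)(C)C(C)(C)C
A8 | alternative 3 | 4-[(tert-butyldimethylsilyl)oxy]-2-{4-[(tert-butyldimethylsilyl)oxy]-3-methoxybenzyl}-5-methoxybenzaldehyde | COc1cc(Cc2cc(O[Si](C)(C)C(C)(C)C)c(OC)cc2C=O)ccc1O[Si](C)(C)C(C)(C)C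
A9 | alternative 3 | (2E)-4-oxobut-2-en-1-yl acetate | CC(=O)OC/C=C/C=O
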